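**Retrosynthetic overview**
1. The target is the dimethyl ether of 2,5-dihydroxy-3-(indol-3-yl)-6-[2-(1,1-dimethylallyl)indol-3-yl]-1,4-benzoquinone; the two O–CH3 bonds are made last.
2. Enabling feature: in the quinone ring each C=O carbon (C1, C4) lies between an O-bearing carbon (C2, C5) and an indol-3-yl-bearing carbon (C3, C6). The ring is therefore the bis-enol of a cyclohexane-1,2,4,5-tetraone built from two head-to-tail indolyl–CH2–CO–CO units, and both C(=O)–C(indolyl) bonds (C1–C6 and C4–C3) are cut at once (crossed Claisen plus Dieckmann).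
3. Fragment 1 (nucleophile first): ethyl 3-[2-(1,1-dimethylallyl)indol-3-yl]pyruvate, from the 2-substituted indole (Fischer) by C3 alkylation with a nitrosoacrylate and deoximation.
4. Fragment 2 (acyl donor first): the enol acetonide of N-Boc-indol-3-ylpyruvic acid, a 5-ylidene-1,3-dioxolan-4-one made by a Wittig reaction; its temporary dioxolanone ring and the Boc group are lost in the key step.
5. Ring order: indole ring of fragment 1, temporary dioxolanone ring of fragment 2 (opened again), quinone ring last.

Key step: step 7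

Assumption: compounds 2, 5, 10 and 13 are taken as purchasable; the target has no stereocentre, and the C=N geometry of 5, 7 and 8 is not defined and does not matter, so it is left open in their SMILES.

**Step 1**
Reactants: 1 phenylhydrazine; 2 3,3-dimethylpent-4-en-2-one
Product: 4 2-(2-methylbut-3-en-2-yl)-1H-indole, via phenylhydrazone 3 (not isolated)
Conditions: AcOH (cat.), EtOH, 80 °C; then ZnCl2, xylene, 130 °C
Reagents that add atoms: none
Why: Fischer indole synthesis; the hydrazone of a methyl ketone whose other alpha carbon is quaternary can form the ene-hydrazine only toward the methyl group, so the [3,3]-shift and loss of ammonia should give the 2-substituted, 3-unsubstituted indole with the 1,1-dimethylallyl group intact.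

**Step 2**
Reactants: 4 2-(2-methylbut-3-en-2-yl)-1H-indole; 5 ethyl 3-bromo-2-(hydroxyimino)propanoate
Product: 7 ethyl 2-(hydroxyimino)-3-[2-(2-methylbut-3-en-2-yl)-1H-indol-3-yl]propanoate, via nitrosoalkene 6 (not isolated)
Conditions: Na2CO3, CH2Cl2, rt (5 added in portions)
Reagents that add atoms: none
Why: Base-induced 1,4-elimination of HBr should give the nitrosoalkene 6, which the nucleophilic indole C3 traps at its unhindered CH2 terminus (Gilchrist-type conjugate addition of an indole to a nitrosoalkene), and rearomatisation leaves the oxime.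

**Step 3**
Reactants: 7 ethyl 2-(hydroxyimino)-3-[2-(2-methylbut-3-en-2-yl)-1H-indol-3-yl]propanoate
Product: 9 ethyl 3-[2-(2-methylbut-3-en-2-yl)-1H-indol-3-yl]-2-oxopropanoate, via imino ester 8 (not isolated)
Conditions: TiCl3 (aq.), NH4OAc, THF–H2O, 0 °C to rt
Reagents that add atoms: water, O
Why: Reductive deoximation; TiCl3 should cleave the N–O bond to the N–H imine 8, which is hydrolysed in the buffered aqueous medium to the alpha-keto ester without acid strong enough to touch the 1,1-dimethylallyl group.

**Step 4**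
Reactants: 10 2,2-dimethyl-1,3-dioxolan-4-one
Product: 11 5-bromo-2,2-dimethyl-1,3-dioxolan-4-one (racemic)
Conditions: NBS, AIBN (cat.), PhCF3, 80 °C
Reagents that add atoms: N-bromosuccinimide, O=C1CCC(=O)N1Br
Why: Wohl–Ziegler radical bromination should take place at C5, the only captodative C–H (between the lactone carbonyl and a ring oxygen).

**Step 5**
Reactants: 11 5-bromo-2,2-dimethyl-1,3-dioxolan-4-one
Product: 12 (2,2-dimethyl-5-oxo-1,3-dioxolan-4-yl)triphenylphosphonium bromide (racemic)
Conditions: PPh3, toluene, rt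
Reagents that add atoms: triphenylphosphine, c1ccc(cc1)P(c1ccccc1)c1ccccc1
Why: Nucleophilic substitution of the activated alpha-bromo acetal-type bromide by the phosphine should give the phosphonium salt, which precipitates.

**Step 6**
Reactants: 12 (2,2-dimethyl-5-oxo-1,3-dioxolan-4-yl)triphenylphosphonium bromide; 13 tert-butyl 3-formyl-1H-indole-1-carboxylate
Product: 15 tert-butyl 3-[(Z)-(2,2-dimethyl-5-oxo-1,3-dioxolan-4-ylidene)methyl]-1H-indole-1-carboxylate, via phosphorus ylide 14 (not isolated)
Conditions: Et3N, CH2Cl2, rt to 40 °C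
Reagents that add atoms: none
Why: Wittig olefination with the ester-stabilised ylide 14; the N-Boc group makes the indole-3-carbaldehyde a normal electrophilic aryl aldehyde, and the expected (Z)-alkene (indole cis to the ring oxygen) has a geometry that is erased in step 7 anyway.

**Step 7**
Reactants: 9 ethyl 3-[2-(2-methylbut-3-en-2-yl)-1H-indol-3-yl]-2-oxopropanoate; 15 tert-butyl 3-[(Z)-(2,2-dimethyl-5-oxo-1,3-dioxolan-4-ylidene)methyl]-1H-indole-1-carboxylate
Product: 18 2,5-dihydroxy-3-(1H-indol-3-yl)-6-[2-(2-methylbut-3-en-2-yl)-1H-indol-3-yl]cyclohexa-2,5-diene-1,4-dione, via trioxohexanoate adduct 16 (not isolated), via N-Boc dihydroxyquinone 17 (not isolated)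
Conditions: 9, LiN(SiMe3)2 (1.05 equiv), THF, −78 °C; then 15, −78 to 0 °C; then NaOEt (5 equiv), EtOH, 0 to 50 °C; aq. HCl work-up at 0 °C
Reagents that add atoms: none
Why: Proposed new method: the preformed lithium enolate of 9 (ester deactivated, indole N–H untouched) should attack the lactone carbonyl of 15, and the tetrahedral intermediate collapses with loss of acetone, which forms the first C–C bond and unmasks the enolate of fragment 2 (adduct 16); ethoxide then makes the dianion of 16, whose indolyl-bearing carbon attacks the ethyl ester in a Dieckmann condensation, and enolisation of the resulting cyclohexane-1,2,4,5-tetraone gives the dihydroxyquinone dianion while ethoxide also removes the N-Boc group. The closest known reactions are the acylation of ester enolates by 5-ylidene-1,3-dioxolan-4-ones with loss of the ketone (pulvinone and tetronic acid syntheses), the Dieckmann condensation, and the base-induced rearrangement of 6-arylidene-pyran-2,5-diones to 2,5-dihydroxy-3,6-diarylbenzoquinones; what is new is running them as one crossed union of two different indolylpyruvate units. The quinone ring closes by a 6-(enolendo)-exo-trig attack of the enolate carbon on the ester carbonyl; no stereocentre is formed and the alkene geometry of 15 is erased. The step needs cross-union over homo-union, which is secured because the nucleophilic carbon of fragment 2 stays locked as a vinyl carbon of the enol acetonide until its carbonyl has been acylated and no alkoxide is present at that stage, so each fragment can play only one role first. It also needs C–C over C–O ring closure, which is secured thermodynamically: O-acylated or lactone (pyran-2,5-dione) isomers are reopened by ethoxide and funnel to the doubly vinylogous carboxylate dianion of 18, the most stabilised species in the manifold.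

**Step 8**
Reactants: 18 2,5-dihydroxy-3-(1H-indol-3-yl)-6-[2-(2-methylbut-3-en-2-yl)-1H-indol-3-yl]cyclohexa-2,5-diene-1,4-dione
Product: 19 3-(1H-indol-3-yl)-2,5-dimethoxy-6-[2-(2-methylbut-3-en-2-yl)-1H-indol-3-yl]cyclohexa-2,5-diene-1,4-dione
Conditions: Me2SO4 (2.5 equiv), K2CO3, acetone, rt to 40 °C
Reagents that add atoms: dimethyl sulfate, COS(=O)(=O)OC
Why: O-Alkylation of the two vinylogous carboxylic acid hydroxyls, which are far more acidic than the indole N–H that K2CO3 does not deprotonate; the para-quinonoid 2,5-dimethoxy isomer is the expected, more stable product of such methylations.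

**Compound list**
1 | phenylhydrazine | NNc1ccccc1 | starting material
2 | 3,3-dimethylpent-4-en-2-one | CC(=O)C(C)(C)C=C | starting material
3 | 1-[(2E)-3,3-dimethylpent-4-en-2-ylidene]-2-phenylhydrazine (phenylhydrazone of 2) | C/C(=N\Nc1ccccc1)C(C)(C)C=C | intermediate
4 | 2-(2-methylbut-3-en-2-yl)-1H-indole | C=CC(C)(C)c1cc2ccccc2[nH]1 | intermediate
5 | ethyl 3-bromo-2-(hydroxyimino)propanoate | CCOC(=O)C(CBr)=NO | starting material
6 | ethyl 2-nitrosoprop-2-enoate | CCOC(=O)C(=C)N=O | intermediate
7 | ethyl 2-(hydroxyimino)-3-[2-(2-methylbut-3-en-2-yl)-1H-indol-3-yl]propanoate | CCOC(=O)C(Cc1c(C(C)(C)C=C)[nH]c2ccccc12)=NO | intermediate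
8 | ethyl 2-imino-3-[2-(2-methylbut-3-en-2-yl)-1H-indol-3-yl]propanoate | CCOC(=O)C(=N)Cc1c(C(C)(C)C=C)[nH]c2ccccc12 | intermediate
9 | ethyl 3-[2-(2-methylbut-3-en-2-yl)-1H-indol-3-yl]-2-oxopropanoate (fragment 1) | CCOC(=O)C(=O)Cc1c(C(C)(C)C=C)[nH]c2ccccc12 | intermediate
10 | 2,2-dimethyl-1,3-dioxolan-4-one | CC1(C)OCC(=O)O1 | starting material
11 | 5-bromo-2,2-dimethyl-1,3-dioxolan-4-one (racemic) | CC1(C)OC(Br)C(=O)O1 | intermediate
12 | (2,2-dimethyl-5-oxo-1,3-dioxolan-4-yl)triphenylphosphonium bromide (racemic) | CC1(C)OC(C(=O)O1)[P+](c1ccccc1)(c1ccccc1)c1ccccc1.[Br-] | intermediate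
13 | tert-butyl 3-formyl-1H-indole-1-carboxylate | CC(C)(C)OC(=O)n1cc(C=O)c2ccccc21 | starting material
14 | 2,2-dimethyl-5-(triphenyl-λ5-phosphanylidene)-1,3-dioxolan-4-one | CC1(C)OC(=P(c2ccccc2)(c2ccccc2)c2ccccc2)C(=O)O1 | intermediate
15 | tert-butyl 3-[(Z)-(2,2-dimethyl-5-oxo-1,3-dioxolan-4-ylidene)methyl]-1H-indole-1-carboxylate (fragment 2) | CC(C)(C)OC(=O)n1cc(/C=C2\OC(C)(C)OC2=O)c2ccccc21 | intermediate
16 | ethyl 6-[1-(tert-butoxycarbonyl)-1H-indol-3-yl]-3-[2-(2-methylbut-3-en-2-yl)-1H-indol-3-yl]-2,4,5-trioxohexanoate (drawn as the triketo tautomer; the C3–H centre is enolisable and not a defined stereocentre) | CCOC(=O)C(=O)C(c1c(C(C)(C)C=C)[nH]c2ccccc12)C(=O)C(=O)Cc1cn(C(=O)OC(C)(C)C)c2ccccc12 | intermediate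
17 | tert-butyl 3-{2,5-dihydroxy-4-[2-(2-methylbut-3-en-2-yl)-1H-indol-3-yl]-3,6-dioxocyclohexa-1,4-dien-1-yl}-1H-indole-1-carboxylate | C=CC(C)(C)c1[nH]c2ccccc2c1C1=C(O)C(=O)C(c2cn(C(=O)OC(C)(C)C)c3ccccc23)=C(O)C1=O | intermediate
18 | 2,5-dihydroxy-3-(1H-indol-3-yl)-6-[2-(2-methylbut-3-en-2-yl)-1H-indol-3-yl]cyclohexa-2,5-diene-1,4-dione | C=CC(C)(C)c1[nH]c2ccccc2c1C1=C(O)C(=O)C(c2c[nH]c3ccccc23)=C(O)C1=O | intermediate
19 | 3-(1H-indol-3-yl)-2,5-dimethoxy-6-[2-(2-methylbut-3-en-2-yl)-1H-indol-3-yl]cyclohexa-2,5-diene-1,4-dione | C=CC(C)(C)c1[nH]c2ccccc2c1C1=C(OC)C(=O)C(c2c[nH]c3ccccc23)=C(OC)C1=O | target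

**Step count**
Total steps: 8. Longest linear sequence: 5 steps (steps 1, 2, 3, 7, 8 or steps 4, 5, 6, 7, 8).

**Steps most likely to fail**

Step 7 (proposed new method). The cascade may stall or leave the intended path. Possible processes are aldol-type five-membered ring closure onto the central ketone, self-condensation of the keto ester enolate, scrambling to homo-dimers if the dioxolanone is opened before it is acylated, or an incomplete lactone-to-carbocycle transposition. The fallback uses the known stepwise arylation of a haloquinone and sets out from 4. Acid-promoted conjugate addition of 4 to 2,5-dichloro-1,4-benzoquinone (AcOH, THF, rt) should give 2,5-dichloro-3-[2-(2-methylbut-3-en-2-yl)-1H-indol-3-yl]benzene-1,4-diol F1. DDQ then oxidises this to 2,5-dichloro-3-[2-(2-methylbut-3-en-2-yl)-1H-indol-3-yl]cyclohexa-2,5-diene-1,4-dione F2. A second acid-promoted addition, now of commercial indole, should give 2,5-dichloro-3-(1H-indol-3-yl)-6-[2-(2-methylbut-3-en-2-yl)-1H-indol-3-yl]benzene-1,4-diol F3, and DDQ oxidation gives 2,5-dichloro-3-(1H-indol-3-yl)-6-[2-(2-methylbut-3-en-2-yl)-1H-indol-3-yl]cyclohexa-2,5-diene-1,4-dione F4. Displacement of both chlorides with NaOH in MeOH–H2O at reflux returns to the route at 18.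

Step 3. The deoximation may fail through over-reduction or reductive coupling of the alpha-keto ester, incomplete hydrolysis of the imine, or aldol self-condensation of the product during isolation. The fallback avoids the oxime and sets out from 4. SnCl4-promoted opening of ethyl oxirane-2-carboxylate at its CH2 terminus by the indole C3 (CH2Cl2, −20 °C) should give ethyl 2-hydroxy-3-[2-(2-methylbut-3-en-2-yl)-1H-indol-3-yl]propanoate F5 (racemic). Dess–Martin periodinane with NaHCO3 in CH2Cl2 then oxidises it to 9, where the route is rejoined.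

Step 6. The olefination may be slow, with decomposition of the ylide or hydrolytic opening of the dioxolanone competing. The fallback is an aldol–elimination sequence that sets out from 10 and 13. The lithium enolate of 10 (LiN(iPr)2, THF, −78 °C) adds to 13 to give tert-butyl 3-[(2,2-dimethyl-5-oxo-1,3-dioxolan-4-yl)(hydroxy)methyl]-1H-indole-1-carboxylate F6 (diastereomer mixture). Acetylation (Ac2O, DMAP) gives tert-butyl 3-[(acetyloxy)(2,2-dimethyl-5-oxo-1,3-dioxolan-4-yl)methyl]-1H-indole-1-carboxylate F7. E1cB elimination with DBU returns to the route at 15.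

Further compounds
F1 | step 7 | 2,5-dichloro-3-[2-(2-methylbut-3-en-2-yl)-1H-indol-3-yl]benzene-1,4-diol | C=CC(C)(C)c1[nH]c2ccccc2c1-c1c(Cl)c(O)cc(Cl)c1O
F2 | step 7 | 2,5-dichloro-3-[2-(2-methylbut-3-en-2-yl)-1H-indol-3-yl]cyclohexa-2,5-diene-1,4-dione | C=CC(C)(C)c1[nH]c2ccccc2c1C1=C(Cl)C(=O)C=C(Cl)C1=O
F3 | step 7 | 2,5-dichloro-3-(1H-indol-3-yl)-6-[2-(2-methylbut-3-en-2-yl)-1H-indol-3-yl]benzene-1,4-diol | C=CC(C)(C)c1[nH]c2ccccc2c1-c1c(Cl)c(O)c(-c2c[nH]c3ccccc23)c(Cl)c1O
F4 | step 7 | 2,5-dichloro-3-(1H-indol-3-yl)-6-[2-(2-methylbut-3-en-2-yl)-1H-indol-3-yl]cyclohexa-2,5-diene-1,4-dione | C=CC(C)(C)c1[nH]c2ccccc2c1C1=C(Cl)C(=O)C(c2c[nH]c3ccccc23)=C(Cl)C1=O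
F5 | step 3 | ethyl 2-hydroxy-3-[2-(2-methylbut-3-en-2-yl)-1H-indol-3-yl]propanoate (racemic) | CCOC(=O)C(O)Cc1c(C(C)(C)C=C)[nH]c2ccccc12
F6 | step 6 | tert-butyl 3-[(2,2-dimethyl-5-oxo-1,3-dioxolan-4-yl)(hydroxy)methyl]-1H-indole-1-carboxylate (diastereomer mixture) | CC(C)(C)OC(=O)n1cc(C(O)C2OC(C)(C)OC2=O)c2ccccc21
F7 | step 6 | tert-butyl 3-[(acetyloxy)(2,2-dimethyl-5-oxo-1,3-dioxolan-4-yl)methyl]-1H-indole-1-carboxylate (diastereomer mixture) | CC(=O)OC(c1cn(C(=O)OC(C)(C)C)c2ccccc12)C1OC(C)(C)OC1=O
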